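**Retrosynthetic overview**

- The target comes from its bridged methyl enol ether by O-demethylation; the C1 isobutyryl and C5 prenyl groups are put on a bare bicyclo[3.3.1]non-3-ene-2,9-dione core by two bridgehead lithiations.
- That core comes from a cis-fused hydrindane β-hydroxy vinylogous ester by an oxidative semipinacol 1,2-alkyl shift: the cyclopentane CH2 moves from the carbinol carbon to the neighbouring ring carbon, expanding the five-membered ring to ring B.
- The hydrindane comes from a 3,3,4-trisubstituted cyclopentanone enolate and diketene (C-acylation/aldol annulation builds ring A).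
- The enolate comes from (S)-3-methyl-4-prenylcyclopent-2-enone by anti-selective copper-catalysed addition of homoprenyl Grignard; the enone comes from a Stork–Danheiser transposition.
- The first stereocentre is set by a new enantioselective Pd-catalysed α′-prenylation of 3-methoxycyclopent-2-enone. Ring order: cyclopentane (bought), then ring A (annulation), then ring B (ring expansion).

Assumption: the target is one enol tautomer of an equilibrating bridged 1,3-diketone and is obtained as that mixture; in step 1 the ligand enantiomer that delivers the (S)-product is to be fixed in a first screen.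

The route is a design on paper; no step has been run.

**Step 1**
Reactants: 1 3-methoxycyclopent-2-en-1-one; 2 1-chloro-3-methylbut-2-ene (prenyl chloride)
Product: 4 (S)-3-methoxy-5-(3-methylbut-2-en-1-yl)cyclopent-2-en-1-one, via lithium dienolate 3 (not isolated)
Conditions: LiN(SiMe3)2, LiCl, THF, −78 °C; then 2, [Pd(η3-C3H5)Cl]2 (2.5 mol %), N,N′-(trans-cyclohexane-1,2-diyl)bis[2-(diphenylphosphanyl)benzamide] (6 mol %) of the handedness that gives (S)-4, −78 → −40 °C
Reagents that add atoms: none
Why: Proposed new method: the LiCl-deaggregated cross-conjugated lithium dienolate 3 attacks, outer-sphere and at the unsubstituted allyl terminus, the π-prenyl complex of divalent palladium formed by ionisation of 2 at the chiral zerovalent palladium catalyst, whose bis(amide)–diphosphine pocket differentiates the two enolate faces and so sets the tertiary α′-centre as (S), while the low temperature, the poor proton shuttle HN(SiMe3)2 and the slow uncatalysed SN2 of the allylic chloride hold back racemisation, dialkylation and racemic background; the closest known reaction type is the palladium-catalysed asymmetric allylic alkylation (Tsuji–Trost) of preformed lithium ketone enolates and its decarboxylative variant on vinylogous esters, neither shown for direct α′-prenylation of a 3-alkoxycyclopentenone to a tertiary centre.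

**Step 2**
Reactants: 4 (S)-3-methoxy-5-(3-methylbut-2-en-1-yl)cyclopent-2-en-1-one
Product: 6 (S)-3-methyl-4-(3-methylbut-2-en-1-yl)cyclopent-2-en-1-one, via lithium alkoxide 5 (not isolated)
Conditions: MeLi, CeCl3, THF, −78 °C; then 1 M HCl, 0 °C
Reagents that add atoms: methyllithium, [Li]C
Why: 1,2-addition of the weakly basic organocerium to the vinylogous ester carbonyl, then acid hydrolysis of the enol ether and loss of water, transposes the enone (Stork–Danheiser sequence); the prenyl-bearing stereocentre is carried over untouched and the carbinol centre of 5 is destroyed.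

**Step 3**
Reactants: 6 (S)-3-methyl-4-(3-methylbut-2-en-1-yl)cyclopent-2-en-1-one; 7 5-bromo-2-methylpent-2-ene (homoprenyl bromide)
Product: 9 trimethyl{[(3R,4S)-3-methyl-3-(4-methylpent-3-en-1-yl)-4-(3-methylbut-2-en-1-yl)cyclopent-1-en-1-yl]oxy}silane, via Grignard reagent 8 (not isolated)
Conditions: 7, Mg, THF, 23 °C; then 6, CuBr·SMe2 (10 mol %), Me3SiCl, THF, −78 → −40 °C
Reagents that add atoms: chlorotrimethylsilane, C[Si](C)(C)Cl
Why: the Me3SiCl-accelerated copper-catalysed conjugate addition of the Grignard reagent builds the quaternary carbon with the homoprenyl group anti to the neighbouring prenyl group (methyl cis to prenyl) and traps the enolate regiospecifically as the silyl enol ether.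

**Step 4**
Reactants: 9 trimethyl{[(3R,4S)-3-methyl-3-(4-methylpent-3-en-1-yl)-4-(3-methylbut-2-en-1-yl)cyclopent-1-en-1-yl]oxy}silane; 10 diketene (4-methylideneoxetan-2-one)
Product: 13 (2S,3R,3aR,7aS)-7a-hydroxy-6-methoxy-3-methyl-3-(4-methylpent-3-en-1-yl)-2-(3-methylbut-2-en-1-yl)-1,2,3,3a,7,7a-hexahydro-4H-inden-4-one, via lithium enolate 11 (not isolated), via lithium diketonate 12 (not isolated)
Conditions: MeLi, THF, 0 °C; 10, −78 → −40 °C; then Me2SO4, DMPU, −40 → 0 °C
Reagents that add atoms: dimethyl sulfate, COS(=O)(=O)OC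
Why: C-acylation of the regiodefined enolate by diketene frees the terminal methyl-ketone enolate, which closes on the cyclopentanone carbonyl (acylation/intramolecular aldol annulation) to the cis-fused hydrindane; diketene approaches the face away from the C4 prenyl group, which sets C3a, the cis fusion sets C7a, and the lithium β-diketonate is then O-methylated at its less hindered oxygen (the one next to the CH2), giving the 6-methoxy enone.

**Step 5**
Reactants: 13 (2S,3R,3aR,7aS)-7a-hydroxy-6-methoxy-3-methyl-3-(4-methylpent-3-en-1-yl)-2-(3-methylbut-2-en-1-yl)-1,2,3,3a,7,7a-hexahydro-4H-inden-4-one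
Product: 15 (1S,5R,7S,8R)-4-methoxy-8-methyl-7-(3-methylbut-2-en-1-yl)-8-(4-methylpent-3-en-1-yl)bicyclo[3.3.1]non-3-ene-2,9-dione, via C7 iodane 14 (not isolated)
Conditions: PhI(OAc)2, KOH, MeOH, −10 → 0 °C
Reagents that add atoms: none
Why: hydroxide forms the extended (γ) dienolate of the vinylogous ester, which is captured by trivalent iodine at C7 on the face cis to the 7a-OH, and loss of iodobenzene then drives an anti-periplanar 1,2-shift of the cyclopentane CH2 from C7a to C7 pushed by the C7a oxygen (semipinacol ring expansion); the suprafacial migration on the cis-fused ring makes the new bridgehead C5 follow from C1, and the O/I cis arrangement disfavours epoxide closure.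

**Step 6**
Reactants: 15 (1S,5R,7S,8R)-4-methoxy-8-methyl-7-(3-methylbut-2-en-1-yl)-8-(4-methylpent-3-en-1-yl)bicyclo[3.3.1]non-3-ene-2,9-dione; 16 1-bromo-3-methylbut-2-ene (prenyl bromide)
Product: 18 (1S,5R,7S,8R)-4-methoxy-8-methyl-5,7-bis(3-methylbut-2-en-1-yl)-8-(4-methylpent-3-en-1-yl)bicyclo[3.3.1]non-3-ene-2,9-dione, via bridgehead organolithium 17 (not isolated)
Conditions: LiN(i-Pr)2, THF, −78 °C; then 16, −78 → 0 °C
Reagents that add atoms: none
Why: the C5–H (α to the C9 ketone, γ to the enone carbonyl and next to the lithium-coordinating methoxy group) is removed kinetically in preference to the C1–H shielded by the quaternary C8, and the bridgehead organolithium is alkylated with retention, which the bicycle enforces (bridgehead lithiation–alkylation).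

**Step 7**
Reactants: 18 (1S,5R,7S,8R)-4-methoxy-8-methyl-5,7-bis(3-methylbut-2-en-1-yl)-8-(4-methylpent-3-en-1-yl)bicyclo[3.3.1]non-3-ene-2,9-dione; 19 2-methylpropanoyl chloride (isobutyryl chloride)
Product: 22 (1S,5R,7S,8R)-4-methoxy-8-methyl-5,7-bis(3-methylbut-2-en-1-yl)-8-(4-methylpent-3-en-1-yl)-1-(2-methylpropanoyl)-3-(trimethylsilyl)bicyclo[3.3.1]non-3-ene-2,9-dione, via C3 silane 20 (not isolated), via bridgehead organolithium 21 (not isolated)
Conditions: lithium 2,2,6,6-tetramethylpiperidide (1.2 equiv), Me3SiCl (1.1 equiv), THF, −78 °C; then lithium 2,2,6,6-tetramethylpiperidide (3 equiv), −78 → −40 °C; then 19, −78 °C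
Reagents that add atoms: chlorotrimethylsilane, C[Si](C)(C)Cl
Why: in-situ silylation blocks the competing vinylic C3–H, after which the only remaining acidic site, the bridgehead C1–H between the C2 and C9 carbonyls, is lithiated and C-acylated by the acid chloride with retention (bridgehead lithiation–acylation).

**Step 8**
Reactants: 22 (1S,5R,7S,8R)-4-methoxy-8-methyl-5,7-bis(3-methylbut-2-en-1-yl)-8-(4-methylpent-3-en-1-yl)-1-(2-methylpropanoyl)-3-(trimethylsilyl)bicyclo[3.3.1]non-3-ene-2,9-dione
Product: 24 (1R,5R,7S,8R)-4-hydroxy-8-methyl-5,7-bis(3-methylbut-2-en-1-yl)-8-(4-methylpent-3-en-1-yl)-1-(2-methylpropanoyl)bicyclo[3.3.1]non-3-ene-2,9-dione, via lithium enolate 23 (not isolated)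
Conditions: LiCl, DMSO, 120 °C; then 1 M HCl, THF, 23 °C
Reagents that add atoms: none
Why: chloride cleaves the methyl enol ether by SN2 at methyl (Krapcho-type dealkylation) and the resulting 2-silyl-1,3-diketonate is protodesilylated on acidic work-up, releasing the enolised trione without touching any stereocentre.

**Compound list**

1 | 3-methoxycyclopent-2-en-1-one | COC1=CC(=O)CC1 | starting material
2 | 1-chloro-3-methylbut-2-ene (prenyl chloride) | CC(C)=CCCl | starting material
3 | lithium 4-methoxycyclopenta-1,4-dien-1-olate | [Li+].COC1=CC([O-])=CC1 | intermediate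
4 | (S)-3-methoxy-5-(3-methylbut-2-en-1-yl)cyclopent-2-en-1-one | COC1=CC(=O)[C@@H](CC=C(C)C)C1 | intermediate
5 | lithium (1S,5S)-3-methoxy-1-methyl-5-(3-methylbut-2-en-1-yl)cyclopent-2-en-1-olate (major epimer, methyl trans to prenyl) | [Li+].COC1=C[C@@](C)([O-])[C@@H](CC=C(C)C)C1 | intermediate
6 | (S)-3-methyl-4-(3-methylbut-2-en-1-yl)cyclopent-2-en-1-one | CC1=CC(=O)C[C@@H]1CC=C(C)C | intermediate
7 | 5-bromo-2-methylpent-2-ene (homoprenyl bromide) | CC(C)=CCCBr | starting material
8 | (4-methylpent-3-en-1-yl)magnesium bromide | CC(C)=CCC[Mg]Br | intermediate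
9 | trimethyl{[(3R,4S)-3-methyl-3-(4-methylpent-3-en-1-yl)-4-(3-methylbut-2-en-1-yl)cyclopent-1-en-1-yl]oxy}silane | CC(C)=CCC[C@]1(C)[C@@H](CC=C(C)C)CC(O[Si](C)(C)C)=C1 | intermediate
10 | diketene (4-methylideneoxetan-2-one) | C=C1CC(=O)O1 | starting material
11 | lithium (3R,4S)-3-methyl-3-(4-methylpent-3-en-1-yl)-4-(3-methylbut-2-en-1-yl)cyclopent-1-en-1-olate | [Li+].CC(C)=CCC[C@]1(C)[C@@H](CC=C(C)C)CC([O-])=C1 | intermediate
12 | lithium (2S,3R,3aR,7aS)-7a-hydroxy-3-methyl-3-(4-methylpent-3-en-1-yl)-2-(3-methylbut-2-en-1-yl)-4-oxo-2,3,3a,4,7,7a-hexahydro-1H-inden-6-olate | [Li+].CC(C)=CCC[C@]1(C)[C@@H](CC=C(C)C)C[C@]2(O)CC([O-])=CC(=O)[C@H]12 | intermediate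
13 | (2S,3R,3aR,7aS)-7a-hydroxy-6-methoxy-3-methyl-3-(4-methylpent-3-en-1-yl)-2-(3-methylbut-2-en-1-yl)-1,2,3,3a,7,7a-hexahydro-4H-inden-4-one (cis-fused) | CC(C)=CCC[C@]1(C)[C@@H](CC=C(C)C)C[C@]2(O)CC(OC)=CC(=O)[C@H]12 | intermediate
14 | 7-[methoxy(phenyl)iodanyl] derivative of 13 (trivalent iodine on C7, cis to the 7a-OH, anti to the migrating bond) | CC(C)=CCC[C@]1(C)[C@@H](CC=C(C)C)C[C@]2(O)[C@@H](I(OC)c3ccccc3)C(OC)=CC(=O)[C@H]12 | intermediate
15 | (1S,5R,7S,8R)-4-methoxy-8-methyl-7-(3-methylbut-2-en-1-yl)-8-(4-methylpent-3-en-1-yl)bicyclo[3.3.1]non-3-ene-2,9-dione | CC(C)=CCC[C@]1(C)[C@@H](CC=C(C)C)C[C@H]2C(=O)[C@@H]1C(=O)C=C2OC | intermediate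
16 | 1-bromo-3-methylbut-2-ene (prenyl bromide) | CC(C)=CCBr | starting material
17 | 5-lithio derivative of 15 (lithium exo on bridgehead C5) | CC(C)=CCC[C@]1(C)[C@@H](CC=C(C)C)C[C@@]2([Li])C(=O)[C@@H]1C(=O)C=C2OC | intermediate
18 | (1S,5R,7S,8R)-4-methoxy-8-methyl-5,7-bis(3-methylbut-2-en-1-yl)-8-(4-methylpent-3-en-1-yl)bicyclo[3.3.1]non-3-ene-2,9-dione | CC(C)=CCC[C@]1(C)[C@@H](CC=C(C)C)C[C@@]2(CC=C(C)C)C(=O)[C@@H]1C(=O)C=C2OC | intermediate
19 | 2-methylpropanoyl chloride (isobutyryl chloride) | CC(C)C(=O)Cl | starting material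
20 | (1R,5R,7S,8R)-4-methoxy-8-methyl-5,7-bis(3-methylbut-2-en-1-yl)-8-(4-methylpent-3-en-1-yl)-3-(trimethylsilyl)bicyclo[3.3.1]non-3-ene-2,9-dione | CC(C)=CCC[C@]1(C)[C@@H](CC=C(C)C)C[C@@]2(CC=C(C)C)C(=O)[C@@H]1C(=O)C([Si](C)(C)C)=C2OC | intermediate
21 | 1-lithio derivative of 20 (lithium exo on bridgehead C1) | CC(C)=CCC[C@]1(C)[C@@H](CC=C(C)C)C[C@@]2(CC=C(C)C)C(=O)[C@]1([Li])C(=O)C([Si](C)(C)C)=C2OC | intermediate
22 | (1S,5R,7S,8R)-4-methoxy-8-methyl-5,7-bis(3-methylbut-2-en-1-yl)-8-(4-methylpent-3-en-1-yl)-1-(2-methylpropanoyl)-3-(trimethylsilyl)bicyclo[3.3.1]non-3-ene-2,9-dione | CC(C)=CCC[C@]1(C)[C@@H](CC=C(C)C)C[C@@]2(CC=C(C)C)C(=O)[C@]1(C(=O)C(C)C)C(=O)C([Si](C)(C)C)=C2OC | intermediate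
23 | lithium 4-enolate of O-demethylated 22 (C3 silyl group still in place) | [Li+].CC(C)=CCC[C@]1(C)[C@@H](CC=C(C)C)C[C@@]2(CC=C(C)C)C(=O)[C@]1(C(=O)C(C)C)C(=O)C([Si](C)(C)C)=C2[O-] | intermediate
24 | (1R,5R,7S,8R)-4-hydroxy-8-methyl-5,7-bis(3-methylbut-2-en-1-yl)-8-(4-methylpent-3-en-1-yl)-1-(2-methylpropanoyl)bicyclo[3.3.1]non-3-ene-2,9-dione | CC(C)=CCC[C@]1(C)[C@@H](CC=C(C)C)C[C@@]2(CC=C(C)C)C(=O)[C@]1(C(=O)C(C)C)C(=O)C=C2O | target

**Totals**

Total step count: 8. Longest linear sequence: 8 steps (1 → 24).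

**Steps most likely to fail**

Step 1 (the proposed new enantioselective α′-prenylation): the risk is low enantiomeric excess, racemisation of the tertiary centre, or dialkylation. Fallback with known chemistry, setting out from 1: the lithium enolate made with LiN(i-Pr)2 in THF at −78 °C is alkylated with prenyl bromide 16 (ordinary kinetic α′-alkylation of a vinylogous ester). This gives 4 as a racemate together with its mirror image (R)-3-methoxy-5-(3-methylbut-2-en-1-yl)cyclopent-2-en-1-one F1. The two are separated by preparative chromatography on a chiral stationary phase, and the route is rejoined at 4.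

Step 5 (oxidative ring expansion): the risks are γ-methoxylation instead of the shift, base-induced dehydration and aromatisation of the β-hydroxy enone, and retro-Claisen opening of the product. Fallback, setting out from 13, separates the oxidation from the shift. Me3SiOSO2CF3 and Et3N in CH2Cl2 give 6-methoxy-3-methyl-3-(4-methylpent-3-en-1-yl)-2-(3-methylbut-2-en-1-yl)-4,7a-bis[(trimethylsilyl)oxy]-2,3,3a,7a-tetrahydro-1H-indene F2 (configuration as in 13). N-bromosuccinimide in THF at −78 °C brominates its γ-carbon to give 7-bromo-6-methoxy-3-methyl-3-(4-methylpent-3-en-1-yl)-2-(3-methylbut-2-en-1-yl)-7a-[(trimethylsilyl)oxy]-1,2,3,3a,7,7a-hexahydro-4H-inden-4-one F3 (bromine cis to the silyloxy group). AgOSO2CF3 in CH2Cl2 then ionises the C–Br bond and triggers the same 1,2-shift without base (silver-promoted semipinacol rearrangement of a β-silyloxy bromide), and the route is rejoined at 15.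

Step 7 (one-pot C3 silylation and bridgehead acylation): the risks are incomplete C3 blocking, slow lithiation of the C1–H next to the quaternary C8, and attack of the acid chloride on the amide base. Fallback, setting out from 18: the silylation is run alone and 20 is isolated. C1 is lithiated with lithium 2,2,6,6-tetramethylpiperidide and the small electrophile isobutyraldehyde is added, giving 1-(1-hydroxy-2-methylpropyl)-4-methoxy-8-methyl-5,7-bis(3-methylbut-2-en-1-yl)-8-(4-methylpent-3-en-1-yl)-3-(trimethylsilyl)bicyclo[3.3.1]non-3-ene-2,9-dione F4 (carbinol epimers). Dess–Martin periodinane in CH2Cl2 oxidises the carbinol (aldehyde addition/oxidation instead of direct acylation), and the route is rejoined at 22.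

**Further compounds**

F1 | step 1 | (R)-3-methoxy-5-(3-methylbut-2-en-1-yl)cyclopent-2-en-1-one | COC1=CC(=O)[C@H](CC=C(C)C)C1
F2 | step 5 | 6-methoxy-3-methyl-3-(4-methylpent-3-en-1-yl)-2-(3-methylbut-2-en-1-yl)-4,7a-bis[(trimethylsilyl)oxy]-2,3,3a,7a-tetrahydro-1H-indene (configuration as in 13) | CC(C)=CCC[C@]1(C)[C@@H](CC=C(C)C)C[C@]2(O[Si](C)(C)C)C=C(OC)C=C(O[Si](C)(C)C)[C@H]12
F3 | step 5 | 7-bromo-6-methoxy-3-methyl-3-(4-methylpent-3-en-1-yl)-2-(3-methylbut-2-en-1-yl)-7a-[(trimethylsilyl)oxy]-1,2,3,3a,7,7a-hexahydro-4H-inden-4-one (bromine cis to the silyloxy group) | CC(C)=CCC[C@]1(C)[C@@H](CC=C(C)C)C[C@]2(O[Si](C)(C)C)[C@@H](Br)C(OC)=CC(=O)[C@H]12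
F4 | step 7 | 1-(1-hydroxy-2-methylpropyl)-4-methoxy-8-methyl-5,7-bis(3-methylbut-2-en-1-yl)-8-(4-methylpent-3-en-1-yl)-3-(trimethylsilyl)bicyclo[3.3.1]non-3-ene-2,9-dione (carbinol epimers) | CC(C)=CCC[C@]1(C)[C@@H](CC=C(C)C)C[C@@]2(CC=C(C)C)C(=O)[C@]1(C(O)C(C)C)C(=O)C([Si](C)(C)C)=C2OC
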